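Everything rests on cutting the side chain at C1'–C2' and at the C3' methyl. The quinone ring (ring A) carries at C2 a benzylic C1'H2 bound to an (E)-trisubstituted C2'=C3' alkene with CH3 on C3'; such a unit arises when a 1-alkyne takes up CH3 and a metal on the same face and the metal is then exchanged for a benzyl group. In one flask, zirconium-catalysed methylalumination of the C2'≡C3' alkyne and palladium-catalysed coupling with 2,5-dimethoxy-3-methylbenzyl chloride make both bonds and fix the geometry. The precursor is the C2'–C16' enyne whose (10'R,11'R)-diol, set from nerol by Sharpless epoxidation and Payne inversion, is carried as a bis(triethylsilyl) ether, inert to AlMe3 and to the final oxidation.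

Key step: step 13

Remark: side-chain locants C1'–C16' run outward from the ring-bound CH2 and ring A is the quinone ring; (4-bromobut-1-yn-1-yl)trimethylsilane is assumed to be purchasable.

Step 1
Reactants: 1 nerol
Product: 2 (2S,3R)-2,3-epoxynerol
Conditions: Ti(OiPr)4 (cat.), L-(+)-diethyl tartrate (cat.), t-BuOOH, 4 Å MS, CH2Cl2, −20 °C
Reagents that add atoms: tert-butyl hydroperoxide, CC(C)(C)OO
Why: Sharpless asymmetric epoxidation, in which the Ti(OiPr)4–L-tartrate catalyst delivers oxygen to one face of the allylic alkene only (the remote C6=C7 alkene has no directing hydroxyl) and so sets C2 (S) and C3 (R), the future C10' and C11'.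

Step 2
Reactants: 2 (2S,3R)-2,3-epoxynerol
Product: 4 (2S,3R)-1-(tert-butylsulfanyl)-3,7-dimethyloct-6-ene-2,3-diol, via Payne alkoxide 3 (not isolated)
Conditions: t-BuSH (slow addition), 0.5 M NaOH, t-BuOH–H2O, reflux, N2
Reagents that add atoms: 2-methylpropane-2-thiol, CC(C)(C)S
Why: Payne rearrangement–opening, in which the C1 alkoxide displaces the epoxide oxygen at C2 with inversion (this sets the final 10'R centre, C3 being untouched) and the thiolate traps the small equilibrium share of terminal epoxide at its unhindered CH2.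

Step 3
Reactants: 4 (2S,3R)-1-(tert-butylsulfanyl)-3,7-dimethyloct-6-ene-2,3-diol
Product: 6 (2R)-6-methyl-2-[(2R)-oxiran-2-yl]hept-5-en-2-ol, via sulfonium salt 5 (not isolated)
Conditions: Me3OBF4, CH2Cl2, 0 °C to rt; then NaH (1 equiv), THF, 0 °C
Reagents that add atoms: none
Why: S-Methylation turns the sulfide into a sulfonium leaving group that the neighbouring secondary alkoxide expels by intramolecular 3-exo-tet displacement at C1 (no bond to a stereocentre is broken), and the aprotic base with no excess should keep the epoxy alcohol from drifting back by a reverse Payne shift.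

Step 4
Reactants: 6 (2R)-6-methyl-2-[(2R)-oxiran-2-yl]hept-5-en-2-ol; 7 1-(trimethylsilyl)propyne
Product: 10 (5R,6R)-6,10-dimethylundec-9-en-1-yne-5,6-diol, via lithiated silylpropyne 8 (not isolated), via silylalkyne dialkoxide 9 (not isolated)
Conditions: 7 (3 equiv), n-BuLi, THF, −78 to −20 °C; 6, DMPU, −78 °C to rt; then MeOH, K2CO3, rt
Reagents that add atoms: none
Why: Epoxide opening by a propargylic organolithium at the terminal CH2 (SN2, stereocentres untouched) after the first equivalent has deprotonated the tertiary hydroxyl, followed in the same flask by methoxide-mediated protodesilylation of the alkynylsilane.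

Step 5
Reactants: 10 (5R,6R)-6,10-dimethylundec-9-en-1-yne-5,6-diol
Product: 11 (5R,6R)-6,10-dimethyl-5,6-bis(triethylsilyloxy)undec-9-en-1-yne
Conditions: TESOTf, 2,6-lutidine, CH2Cl2, −78 to 0 °C
Reagents that add atoms: triethylsilyl trifluoromethanesulfonate, CC[Si](CC)(CC)OS(=O)(=O)C(F)(F)F
Why: Silyl triflate silylation is reactive enough for the tertiary as well as the secondary hydroxyl, and silyl ethers are chosen because, unlike a ketal, they are inert to AlMe3 and later block iodoetherification onto C14'=C15' in step 6 and glycol cleavage in step 14.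

Step 6
Reactants: 11 (5R,6R)-6,10-dimethyl-5,6-bis(triethylsilyloxy)undec-9-en-1-yne
Product: 13 (1E,5R,6R)-1-iodo-2,6,10-trimethyl-5,6-bis(triethylsilyloxy)undeca-1,9-diene, via alkenylalane 12 (not isolated)
Conditions: AlMe3, Cp2ZrCl2, CH2Cl2, 0 °C to rt; then I2, THF, −30 to 0 °C
Reagents that add atoms: trimethylaluminium, C[Al](C)C; iodine, II
Why: Negishi carboalumination adds CH3 and Al syn across the terminal alkyne with CH3 on the internal carbon, and iodinolysis of the C–Al bond with retention should give the (E)-iodoalkene that fixes C6'=C7', the trisubstituted alkene being inert to carbometalation.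

Step 7
Reactants: 13 (1E,5R,6R)-1-iodo-2,6,10-trimethyl-5,6-bis(triethylsilyloxy)undeca-1,9-diene; 14 (4-bromobut-1-yn-1-yl)trimethylsilane
Product: 16 (5E,9R,10R)-6,10,14-trimethyl-9,10-bis(triethylsilyloxy)-1-(trimethylsilyl)pentadeca-5,13-dien-1-yne, via alkylzinc bromide 15 (not isolated)
Conditions: 14, Zn dust, I2 (cat.), DMA, 80 °C; then 13, Pd(PPh3)4 (cat.), THF, rt to 45 °C
Reagents that add atoms: none
Why: Negishi coupling, in which zerovalent palladium inserts into the alkenyl C–I bond, the primary alkylzinc (from direct zinc insertion into the bromide) transmetalates and reductive elimination joins C5'–C6' with retention of the (E)-geometry, the standard way to build 1,5-enynes of isoprenoid chains.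

Step 8
Reactants: 16 (5E,9R,10R)-6,10,14-trimethyl-9,10-bis(triethylsilyloxy)-1-(trimethylsilyl)pentadeca-5,13-dien-1-yne
Product: 17 (5E,9R,10R)-6,10,14-trimethyl-9,10-bis(triethylsilyloxy)pentadeca-5,13-dien-1-yne
Conditions: K2CO3, MeOH–THF, rt
Reagents that add atoms: none
Why: Base-mediated protodesilylation of the alkynylsilane, to which the two O–SiEt3 groups are stable.

Step 9
Reactants: 18 4-methoxy-2-methylphenol
Product: 19 2-hydroxy-5-methoxy-3-methylbenzaldehyde
Conditions: MgCl2, Et3N, (CH2O)n, MeCN, reflux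
Reagents that add atoms: formaldehyde (as paraformaldehyde), C=O
Why: Magnesium-mediated ortho-formylation of a phenol (Casnati–Skattebøl reaction), in which the magnesium phenoxide delivers formaldehyde to the only free ortho position and a second formaldehyde oxidises the benzylic alkoxide to the aldehyde.

Step 10
Reactants: 19 2-hydroxy-5-methoxy-3-methylbenzaldehyde
Product: 20 2,5-dimethoxy-3-methylbenzaldehyde
Conditions: MeI, K2CO3, DMF, rt
Reagents that add atoms: iodomethane, CI
Why: Williamson ether synthesis on the phenoxide.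

Step 11
Reactants: 20 2,5-dimethoxy-3-methylbenzaldehyde
Product: 21 (2,5-dimethoxy-3-methylphenyl)methanol
Conditions: NaBH4, MeOH, 0 °C
Reagents that add atoms: none
Why: Borohydride reduction of the aldehyde to the benzylic alcohol.

Step 12
Reactants: 21 (2,5-dimethoxy-3-methylphenyl)methanol
Product: 22 1-(chloromethyl)-2,5-dimethoxy-3-methylbenzene
Conditions: SOCl2, CH2Cl2, 0 °C to rt
Reagents that add atoms: thionyl chloride, O=S(Cl)Cl
Why: Chlorodehydroxylation through the chlorosulfite, giving an electron-rich benzylic chloride that should be used without storage.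

Step 13
Reactants: 17 (5E,9R,10R)-6,10,14-trimethyl-9,10-bis(triethylsilyloxy)pentadeca-5,13-dien-1-yne; 22 1-(chloromethyl)-2,5-dimethoxy-3-methylbenzene
Product: 24 1-[(2E,6E,10R,11R)-3,7,11,15-tetramethyl-10,11-bis(triethylsilyloxy)hexadeca-2,6,14-trien-1-yl]-2,5-dimethoxy-3-methylbenzene, via alkenylalane 23 (not isolated)
Conditions: 17, AlMe3, Cp2ZrCl2, ClCH2CH2Cl, 0 °C to rt; excess AlMe3 removed in vacuo; then 22, Pd(PPh3)4 (cat.), THF, rt
Reagents that add atoms: trimethylaluminium, C[Al](C)C
Why: Cp2ZrCl2 and AlMe3 form a methylzirconocene–aluminate that adds CH3 and metal syn across C2'≡C3' with CH3 on the internal C3', and exchange to aluminium gives the (E)-alkenylalane 23 (Negishi carboalumination). Zerovalent palladium then inserts into the benzylic C–Cl bond of 22, the alkenyl group transfers from aluminium and reductive elimination with retention forms C1'–C2'; this tandem is the known entry to prenylated quinone precursors from 1-alkynes and benzylic chlorides. No ring is closed and no stereocentre is made, and the C2'=C3' geometry follows from syn addition plus retention in the coupling. The step needs methyl delivery to C3' (inherent to a terminal alkyne), reaction at the alkyne only (the three trisubstituted alkenes do not carbometalate) and inert oxygen functions (the silyl ethers neither consume AlMe3 nor open as a ketal would). Removing excess AlMe3 before 22 is added should keep methyl transfer to the benzylpalladium intermediate from competing.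

Step 14
Reactants: 24 1-[(2E,6E,10R,11R)-3,7,11,15-tetramethyl-10,11-bis(triethylsilyloxy)hexadeca-2,6,14-trien-1-yl]-2,5-dimethoxy-3-methylbenzene
Product: 25 2-methyl-6-[(2E,6E,10R,11R)-3,7,11,15-tetramethyl-10,11-bis(triethylsilyloxy)hexadeca-2,6,14-trien-1-yl]cyclohexa-2,5-diene-1,4-dione
Conditions: (NH4)2Ce(NO3)6, MeCN–CH2Cl2–H2O, 0 °C, inverse addition, short contact
Reagents that add atoms: water, O
Why: Oxidative demethylation of a para-dimethoxyarene by tetravalent cerium, in which two single-electron oxidations with addition of water at the ipso carbons and loss of methanol give the para-quinone, inverse addition limits biaryl coupling and the silyl ethers keep the glycol from cerium-mediated cleavage.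

Step 15
Reactants: 25 2-methyl-6-[(2E,6E,10R,11R)-3,7,11,15-tetramethyl-10,11-bis(triethylsilyloxy)hexadeca-2,6,14-trien-1-yl]cyclohexa-2,5-diene-1,4-dione
Product: 26 2-[(2E,6E,10R,11R)-10,11-dihydroxy-3,7,11,15-tetramethylhexadeca-2,6,14-trien-1-yl]-6-methylcyclohexa-2,5-diene-1,4-dione (CNP0229670.3)
Conditions: aq. HF, MeCN, 0 °C
Reagents that add atoms: none
Why: Fluoride-assisted cleavage of both Si–O bonds under mildly acidic conditions that the quinone, the tertiary alcohol and the trisubstituted alkenes should tolerate, with no stereocentre touched.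

Compound list
1 | nerol, (2Z)-3,7-dimethylocta-2,6-dien-1-ol | CC(C)=CCC/C(C)=C\CO | starting material
2 | (2S,3R)-2,3-epoxynerol, [(2S,3R)-3-methyl-3-(4-methylpent-3-en-1-yl)oxiran-2-yl]methanol | CC(C)=CCC[C@@]1(C)O[C@H]1CO | intermediate
3 | Payne alkoxide, sodium (2R)-6-methyl-2-[(2R)-oxiran-2-yl]hept-5-en-2-olate | CC(C)=CCC[C@@](C)([O-])[C@H]1CO1.[Na+] | intermediate
4 | (2S,3R)-1-(tert-butylsulfanyl)-3,7-dimethyloct-6-ene-2,3-diol | CC(C)=CCC[C@@](C)(O)[C@H](O)CSC(C)(C)C | intermediate
5 | sulfonium salt, tert-butyl[(2S,3R)-2,3-dihydroxy-3,7-dimethyloct-6-en-1-yl]methylsulfonium tetrafluoroborate (mixture at sulfur) | CC(C)=CCC[C@@](C)(O)[C@H](O)C[S+](C)C(C)(C)C.F[B-](F)(F)F | intermediate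
6 | (2R)-6-methyl-2-[(2R)-oxiran-2-yl]hept-5-en-2-ol | CC(C)=CCC[C@@](C)(O)[C@H]1CO1 | intermediate
7 | 1-(trimethylsilyl)propyne | CC#C[Si](C)(C)C | starting material
8 | lithiated silylpropyne, [3-(trimethylsilyl)prop-2-yn-1-yl]lithium | [Li]CC#C[Si](C)(C)C | intermediate
9 | silylalkyne dialkoxide, dilithium (5R,6R)-6,10-dimethyl-1-(trimethylsilyl)undec-9-en-1-yne-5,6-diolate | CC(C)=CCC[C@@](C)(O[Li])[C@H](O[Li])CCC#C[Si](C)(C)C | intermediate
10 | (5R,6R)-6,10-dimethylundec-9-en-1-yne-5,6-diol | CC(C)=CCC[C@@](C)(O)[C@H](O)CCC#C | intermediate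
11 | (5R,6R)-6,10-dimethyl-5,6-bis(triethylsilyloxy)undec-9-en-1-yne | CC(C)=CCC[C@@](C)(O[Si](CC)(CC)CC)[C@H](O[Si](CC)(CC)CC)CCC#C | intermediate
12 | alkenylalane, dimethyl[(1E,5R,6R)-2,6,10-trimethyl-5,6-bis(triethylsilyloxy)undeca-1,9-dien-1-yl]alane | CC(C)=CCC[C@@](C)(O[Si](CC)(CC)CC)[C@H](O[Si](CC)(CC)CC)CC/C(C)=C/[Al](C)C | intermediate
13 | (1E,5R,6R)-1-iodo-2,6,10-trimethyl-5,6-bis(triethylsilyloxy)undeca-1,9-diene | CC(C)=CCC[C@@](C)(O[Si](CC)(CC)CC)[C@H](O[Si](CC)(CC)CC)CC/C(C)=C/I | intermediate
14 | (4-bromobut-1-yn-1-yl)trimethylsilane | C[Si](C)(C)C#CCCBr | starting material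
15 | alkylzinc bromide, [4-(trimethylsilyl)but-3-yn-1-yl]zinc bromide | C[Si](C)(C)C#CCC[Zn]Br | intermediate
16 | (5E,9R,10R)-6,10,14-trimethyl-9,10-bis(triethylsilyloxy)-1-(trimethylsilyl)pentadeca-5,13-dien-1-yne | CC(C)=CCC[C@@](C)(O[Si](CC)(CC)CC)[C@H](O[Si](CC)(CC)CC)CC/C(C)=C/CCC#C[Si](C)(C)C | intermediate
17 | (5E,9R,10R)-6,10,14-trimethyl-9,10-bis(triethylsilyloxy)pentadeca-5,13-dien-1-yne (key-step precursor, C2'–C16', diol as bis-silyl ether) | CC(C)=CCC[C@@](C)(O[Si](CC)(CC)CC)[C@H](O[Si](CC)(CC)CC)CC/C(C)=C/CCC#C | intermediate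
18 | 4-methoxy-2-methylphenol | COc1ccc(O)c(C)c1 | starting material
19 | 2-hydroxy-5-methoxy-3-methylbenzaldehyde | COc1cc(C)c(O)c(C=O)c1 | intermediate
20 | 2,5-dimethoxy-3-methylbenzaldehyde | COc1cc(C)c(OC)c(C=O)c1 | intermediate
21 | (2,5-dimethoxy-3-methylphenyl)methanol | COc1cc(C)c(OC)c(CO)c1 | intermediate
22 | 1-(chloromethyl)-2,5-dimethoxy-3-methylbenzene | ClCc1cc(OC)cc(C)c1OC | intermediate
23 | alkenylalane, dimethyl[(1E,5E,9R,10R)-2,6,10,14-tetramethyl-9,10-bis(triethylsilyloxy)pentadeca-1,5,13-trien-1-yl]alane | CC(C)=CCC[C@@](C)(O[Si](CC)(CC)CC)[C@H](O[Si](CC)(CC)CC)CC/C(C)=C/CC/C(C)=C/[Al](C)C | intermediate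
24 | 1-[(2E,6E,10R,11R)-3,7,11,15-tetramethyl-10,11-bis(triethylsilyloxy)hexadeca-2,6,14-trien-1-yl]-2,5-dimethoxy-3-methylbenzene (key-step product) | CC(C)=CCC[C@@](C)(O[Si](CC)(CC)CC)[C@H](O[Si](CC)(CC)CC)CC/C(C)=C/CC/C(C)=C/Cc1cc(OC)cc(C)c1OC | intermediate
25 | 2-methyl-6-[(2E,6E,10R,11R)-3,7,11,15-tetramethyl-10,11-bis(triethylsilyloxy)hexadeca-2,6,14-trien-1-yl]cyclohexa-2,5-diene-1,4-dione | CC(C)=CCC[C@@](C)(O[Si](CC)(CC)CC)[C@H](O[Si](CC)(CC)CC)CC/C(C)=C/CC/C(C)=C/CC1=CC(=O)C=C(C)C1=O | intermediate
26 | 2-[(2E,6E,10R,11R)-10,11-dihydroxy-3,7,11,15-tetramethylhexadeca-2,6,14-trien-1-yl]-6-methylcyclohexa-2,5-diene-1,4-dione (CNP0229670.3) | CC(C)=CCC[C@@](C)(O)[C@H](O)CC/C(C)=C/CC/C(C)=C/CC1=CC(=O)C=C(C)C1=O | target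

Total steps: 15 (11 in the main line, 4 for the arene). Longest linear sequence: 11 steps (steps 1–8 and 13–15, nerol to target).

Steps most likely to fail

Step 13 (key step). The one-flask sequence may stall at incomplete carbometalation, or the coupling may lose out to methyl transfer from residual AlMe3 and to reductive homocoupling of the benzylic chloride. The fallback joins the two halves with reversed polarity in separate flasks. Setting out from 17, the same methylalumination (alane 23) is quenched with I2 to give the (1E,5E)-iodotriene F1. Compound 22 is converted with Zn dust and LiCl in THF into the benzylic zinc chloride F2. Negishi coupling of F1 with F2 under Pd(PPh3)4 in THF comes back to the route at 24.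

Step 4. The lithium alkoxide of 6 may shift back to the unreactive trisubstituted epoxide (reverse Payne migration) faster than the terminal epoxide is opened, and the ambident organolithium may attack through its allenyl terminus. The fallback removes the alkoxide and changes the mode of activation. Setting out from 6, TESOTf and 2,6-lutidine give the tertiary silyl ether F3. This is opened by 8 at −78 °C with BF3·OEt2 assistance to the secondary alcohol F4. K2CO3 in MeOH then gives the terminal alkyne F5; a silyl shift between the two oxygens at this stage would be harmless. A second silylation with TESOTf comes back to the route at 11.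

Step 7. Slow transmetalation, β-hydride loss from the alkylpalladium intermediate or protonation of the organozinc may erode the coupling. The fallback builds the chain by polar alkylation at C4'–C5' instead. Setting out from 11, the methylalumination of step 6 (alane 12) is quenched with paraformaldehyde to give the (E)-allylic alcohol F6. CBr4 and PPh3 with 2,6-lutidine as buffer give the allylic bromide F7. Alkylation of F7 with lithiated silylpropyne 8 in THF at −78 °C comes back to the route at 16.

Further compounds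
F1 | step 13 | (1E,5E,9R,10R)-1-iodo-2,6,10,14-tetramethyl-9,10-bis(triethylsilyloxy)pentadeca-1,5,13-triene | CC(C)=CCC[C@@](C)(O[Si](CC)(CC)CC)[C@H](O[Si](CC)(CC)CC)CC/C(C)=C/CC/C(C)=C/I
F2 | step 13 | (2,5-dimethoxy-3-methylbenzyl)zinc chloride | COc1cc(C)c(OC)c(C[Zn]Cl)c1
F3 | step 4 | triethyl{[(2R)-6-methyl-2-[(2R)-oxiran-2-yl]hept-5-en-2-yl]oxy}silane | CC(C)=CCC[C@@](C)(O[Si](CC)(CC)CC)[C@H]1CO1
F4 | step 4 | (5R,6R)-6,10-dimethyl-6-(triethylsilyloxy)-1-(trimethylsilyl)undec-9-en-1-yn-5-ol | CC(C)=CCC[C@@](C)(O[Si](CC)(CC)CC)[C@H](O)CCC#C[Si](C)(C)C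
F5 | step 4 | (5R,6R)-6,10-dimethyl-6-(triethylsilyloxy)undec-9-en-1-yn-5-ol | CC(C)=CCC[C@@](C)(O[Si](CC)(CC)CC)[C@H](O)CCC#C
F6 | step 7 | (2E,6R,7R)-3,7,11-trimethyl-6,7-bis(triethylsilyloxy)dodeca-2,10-dien-1-ol | CC(C)=CCC[C@@](C)(O[Si](CC)(CC)CC)[C@H](O[Si](CC)(CC)CC)CC/C(C)=C/CO
F7 | step 7 | (2E,6R,7R)-1-bromo-3,7,11-trimethyl-6,7-bis(triethylsilyloxy)dodeca-2,10-diene | CC(C)=CCC[C@@](C)(O[Si](CC)(CC)CC)[C@H](O[Si](CC)(CC)CC)CC/C(C)=C/CBr
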